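**Retrosynthetic overview**
The target is a (2S)-flavanone. The plan rests on O1 of ring C, which ties the sp3 stereocentre C2 to the ring A carbon C8a, itself wedged between C8 (OMe) and C4a.
Endgame: C4=O is released from an exocyclic C4=CH2 group by oxidative cleavage, then the 3'-O-benzyl ether is hydrogenolysed.
Ring C is the only ring built (rings A and B are bought). It is closed at C8a–O1 by palladium-catalysed etherification of a C8a bromide with the preformed C2 carbinol.
The (S)-homoallylic alcohol derives from a β-hydroxy ketone (silylation, methylenation, desilylation), whose C2–C3 bond and C2 configuration come from a catalytic enantioselective Mukaiyama aldol addition.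
Building blocks: 2-bromo-3,4-dimethoxybenzaldehyde (ring A and C4, with C3 added as a methyl group) and 3-hydroxy-4,5-dimethoxybenzaldehyde (ring B and C2).

Key step: step 9

Remark: the facial sense of the oxazaborolidinone catalyst is carried over from the benzaldehyde/acetophenone enol silane pair (L-tryptophan series: Re attack, R carbinol), so the D-tryptophan series is specified; the configuration and enantiomeric purity of 8 should be checked (Mosher esters, chiral HPLC) before going on.

Step 1
Reactants: 1 3-hydroxy-4,5-dimethoxybenzaldehyde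
Product: 2 3-(benzyloxy)-4,5-dimethoxybenzaldehyde
Conditions: BnBr, K2CO3, DMF, rt to 50 °C
Reagents that add atoms: benzyl bromide, BrCc1ccccc1
Why: Williamson etherification of the only acidic OH should install a benzyl ether that tolerates the Lewis acid, organotitanium, fluoride, palladium/carbonate and OsO4 steps and leaves by hydrogenolysis at the end.

Step 2
Reactants: 3 2-bromo-3,4-dimethoxybenzaldehyde
Product: 4 rac-1-(2-bromo-3,4-dimethoxyphenyl)ethan-1-ol
Conditions: MeMgBr, THF, 0 °C; then H2O/aq NH4Cl
Reagents that add atoms: methylmagnesium bromide, C[Mg]Br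
Why: Grignard 1,2-addition to the aldehyde is much faster than halogen–magnesium exchange at the crowded aryl bromide, and the racemic carbinol centre is erased in step 3.

Step 3
Reactants: 4 rac-1-(2-bromo-3,4-dimethoxyphenyl)ethan-1-ol
Product: 5 1-(2-bromo-3,4-dimethoxyphenyl)ethan-1-one
Conditions: Dess–Martin periodinane, CH2Cl2, 0 °C to rt
Reagents that add atoms: none
Why: Dess–Martin oxidation of a secondary benzylic alcohol runs under near-neutral conditions that leave the aryl bromide and the methyl ethers untouched.

Step 4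
Reactants: 5 1-(2-bromo-3,4-dimethoxyphenyl)ethan-1-one
Product: 6 {[1-(2-bromo-3,4-dimethoxyphenyl)ethenyl]oxy}trimethylsilane
Conditions: TMSOTf, Et3N, CH2Cl2, 0 °C
Reagents that add atoms: trimethylsilyl triflate, C[Si](C)(C)OS(=O)(=O)C(F)(F)F
Why: Soft enolisation and O-silylation of a methyl ketone with a single enolisable position should give only the terminal enol silane needed for the Mukaiyama aldol addition.

Step 5
Reactants: 6 {[1-(2-bromo-3,4-dimethoxyphenyl)ethenyl]oxy}trimethylsilane; 2 3-(benzyloxy)-4,5-dimethoxybenzaldehyde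
Product: 8 (3S)-3-[3-(benzyloxy)-4,5-dimethoxyphenyl]-1-(2-bromo-3,4-dimethoxyphenyl)-3-hydroxypropan-1-one, via trimethylsilyl ether 7 (not isolated)
Conditions: (4R)-2-butyl-4-(1H-indol-3-ylmethyl)-3-tosyl-1,3,2-oxazaborolidin-5-one (20 mol %, preformed from N-tosyl-D-tryptophan and n-BuB(OH)2), EtCN, −78 °C; then 1 M HCl, THF, 0 °C
Reagents that add atoms: none
Why: Catalytic enantioselective Mukaiyama aldol addition through an open transition state, in which 2 binds to boron on the face of the oxazaborolidinone that carries the indolylmethyl group, the indole stacks on the Re face of the formyl group, enol silane 6 adds to the free Si face and sets the future C2 as S, silyl transfer gives 7, and brief cold acid frees the carbinol without dehydration.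

Step 6
Reactants: 8 (3S)-3-[3-(benzyloxy)-4,5-dimethoxyphenyl]-1-(2-bromo-3,4-dimethoxyphenyl)-3-hydroxypropan-1-one
Product: 9 (3S)-3-[3-(benzyloxy)-4,5-dimethoxyphenyl]-1-(2-bromo-3,4-dimethoxyphenyl)-3-[(tert-butyldimethylsilyl)oxy]propan-1-one
Conditions: TBSOTf, 2,6-lutidine, CH2Cl2, −78 to 0 °C
Reagents that add atoms: tert-butyldimethylsilyl triflate, CC(C)(C)[Si](C)(C)OS(=O)(=O)C(F)(F)F
Why: O-silylation with a silyl triflate and a hindered pyridine base at low temperature avoids retro-aldol cleavage and E1cB loss of the β-oxygen, and removes the acidic proton that would consume the titanium reagent.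

Step 7
Reactants: 9 (3S)-3-[3-(benzyloxy)-4,5-dimethoxyphenyl]-1-(2-bromo-3,4-dimethoxyphenyl)-3-[(tert-butyldimethylsilyl)oxy]propan-1-one
Product: 10 {[(1S)-1-[3-(benzyloxy)-4,5-dimethoxyphenyl]-3-(2-bromo-3,4-dimethoxyphenyl)but-3-en-1-yl]oxy}(tert-butyl)dimethylsilane
Conditions: Cp2TiMe2 (3 equiv), toluene, 75 °C, dark
Reagents that add atoms: dimethyltitanocene Cp2TiMe2, C[Ti](C)(C1C=CC=C1)C1C=CC=C1
Why: Petasis methylenation, in which thermally formed Cp2Ti=CH2 undergoes [2+2] addition and cycloreversion with the aryl ketone, is non-basic, so the β-silyloxy group is not eliminated and the aryl bromide stays inert.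

Step 8
Reactants: 10 {[(1S)-1-[3-(benzyloxy)-4,5-dimethoxyphenyl]-3-(2-bromo-3,4-dimethoxyphenyl)but-3-en-1-yl]oxy}(tert-butyl)dimethylsilane
Product: 11 (1S)-1-[3-(benzyloxy)-4,5-dimethoxyphenyl]-3-(2-bromo-3,4-dimethoxyphenyl)but-3-en-1-ol
Conditions: TBAF, AcOH (1:1), THF, rt
Reagents that add atoms: none
Why: Fluoride-induced desilylation breaks only the Si–O bond, so the S carbinol is kept, and the acetic acid buffer keeps the 1,1-disubstituted alkene from migrating.

Step 9
Reactants: 11 (1S)-1-[3-(benzyloxy)-4,5-dimethoxyphenyl]-3-(2-bromo-3,4-dimethoxyphenyl)but-3-en-1-ol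
Product: 12 (2S)-2-[3-(benzyloxy)-4,5-dimethoxyphenyl]-7,8-dimethoxy-4-methylidenechromane
Conditions: Pd(OAc)2 (5 mol %), 2-(di-tert-butylphosphino)-1,1'-binaphthyl (7 mol %), Cs2CO3 (1.5 equiv), toluene, 70–80 °C, Ar
Reagents that add atoms: none
Why: The phosphine-ligated zerovalent palladium generated from Pd(OAc)2 inserts into the C8a–Br bond, Cs2CO3 deprotonates the tethered carbinol so that its oxygen takes the place of bromide on divalent palladium, and C(sp2)–O reductive elimination releases 12 and returns the catalyst. The closest known reaction type is the intramolecular Buchwald–Hartwig C–O coupling of aryl bromides that carry a pendant secondary alcohol, an established entry to 2-substituted chromans. Ring C closes as a six-membered ring by contraction of a seven-membered oxapalladacycle, with the new bond joining the carbinol oxygen (O1) to C8a. No stereocentre is created, and C2 stays S because only its O–H bond is broken in the cycle. The selectivity required is reductive elimination ahead of β-hydride loss from C2–H, and it is secured by the bulky electron-rich di-tert-butyl biaryl phosphine, by the crowding of palladium between the C8 methoxy group and the C4a side chain, and by the short tether. With C4 held as a methylene group, the carbonate base finds no β-hydroxy ketone to cleave or dehydrate, and the alkene cannot intercept the aryl–palladium bond because a Heck closure would need a three- or four-membered ring.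

Step 10
Reactants: 12 (2S)-2-[3-(benzyloxy)-4,5-dimethoxyphenyl]-7,8-dimethoxy-4-methylidenechromane
Product: 14 (2S)-2-[3-(benzyloxy)-4,5-dimethoxyphenyl]-7,8-dimethoxychroman-4-one, via vicinal diol 13 (not isolated)
Conditions: OsO4 (2 mol %), NaIO4 (4 equiv), 2,6-lutidine (2 equiv), 1,4-dioxane–H2O 3:1, rt
Reagents that add atoms: OsO4, O=[Os](=O)(=O)=O (delivers the oxygen); NaIO4, [Na+].[O-]I(=O)(=O)=O (restores it)
Why: Lemieux–Johnson oxidation dihydroxylates the only alkene and cleaves diol 13 in the same flask, and the lutidine-buffered, near-neutral medium should not open the flavanone to its chalcone, so C2 is not scrambled.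

Step 11
Reactants: 14 (2S)-2-[3-(benzyloxy)-4,5-dimethoxyphenyl]-7,8-dimethoxychroman-4-one
Product: 15 (2S)-2-(3-hydroxy-4,5-dimethoxyphenyl)-7,8-dimethoxychroman-4-one (target)
Conditions: H2 (1 atm), Pd/C (10 wt % Pd), EtOAc–EtOH, rt, stopped after uptake of one equivalent
Reagents that add atoms: none
Why: Catalytic hydrogenolysis removes the unhindered primary benzyl aryl ether faster than it attacks the cyclic C2–O1 bond or the C4 aryl ketone, and the neutral medium leaves C2 configurationally intact.

**Compound list**
1 | 3-hydroxy-4,5-dimethoxybenzaldehyde | COc1cc(C=O)cc(O)c1OC | starting material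
2 | 3-(benzyloxy)-4,5-dimethoxybenzaldehyde | COc1cc(C=O)cc(OCc2ccccc2)c1OC | intermediate
3 | 2-bromo-3,4-dimethoxybenzaldehyde | COc1ccc(C=O)c(Br)c1OC | starting material
4 | rac-1-(2-bromo-3,4-dimethoxyphenyl)ethan-1-ol | COc1ccc(C(C)O)c(Br)c1OC | intermediate
5 | 1-(2-bromo-3,4-dimethoxyphenyl)ethan-1-one | COc1ccc(C(C)=O)c(Br)c1OC | intermediate
6 | {[1-(2-bromo-3,4-dimethoxyphenyl)ethenyl]oxy}trimethylsilane | COc1ccc(C(=C)O[Si](C)(C)C)c(Br)c1OC | intermediate
7 | (3S)-3-[3-(benzyloxy)-4,5-dimethoxyphenyl]-1-(2-bromo-3,4-dimethoxyphenyl)-3-[(trimethylsilyl)oxy]propan-1-one | COc1cc([C@@H](O[Si](C)(C)C)CC(=O)c2ccc(OC)c(OC)c2Br)cc(OCc2ccccc2)c1OC | intermediate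
8 | (3S)-3-[3-(benzyloxy)-4,5-dimethoxyphenyl]-1-(2-bromo-3,4-dimethoxyphenyl)-3-hydroxypropan-1-one | COc1cc([C@@H](O)CC(=O)c2ccc(OC)c(OC)c2Br)cc(OCc2ccccc2)c1OC | intermediate
9 | (3S)-3-[3-(benzyloxy)-4,5-dimethoxyphenyl]-1-(2-bromo-3,4-dimethoxyphenyl)-3-[(tert-butyldimethylsilyl)oxy]propan-1-one | COc1cc([C@@H](O[Si](C)(C)C(C)(C)C)CC(=O)c2ccc(OC)c(OC)c2Br)cc(OCc2ccccc2)c1OC | intermediate
10 | {[(1S)-1-[3-(benzyloxy)-4,5-dimethoxyphenyl]-3-(2-bromo-3,4-dimethoxyphenyl)but-3-en-1-yl]oxy}(tert-butyl)dimethylsilane | COc1cc([C@@H](O[Si](C)(C)C(C)(C)C)CC(=C)c2ccc(OC)c(OC)c2Br)cc(OCc2ccccc2)c1OC | intermediate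
11 | (1S)-1-[3-(benzyloxy)-4,5-dimethoxyphenyl]-3-(2-bromo-3,4-dimethoxyphenyl)but-3-en-1-ol | COc1cc([C@@H](O)CC(=C)c2ccc(OC)c(OC)c2Br)cc(OCc2ccccc2)c1OC | intermediate
12 | (2S)-2-[3-(benzyloxy)-4,5-dimethoxyphenyl]-7,8-dimethoxy-4-methylidenechromane | COc1cc([C@@H]2CC(=C)c3ccc(OC)c(OC)c3O2)cc(OCc2ccccc2)c1OC | intermediate
13 | (2S)-2-[3-(benzyloxy)-4,5-dimethoxyphenyl]-4-(hydroxymethyl)-7,8-dimethoxychroman-4-ol (C4 epimers) | COc1cc([C@@H]2CC(O)(CO)c3ccc(OC)c(OC)c3O2)cc(OCc2ccccc2)c1OC | intermediate
14 | (2S)-2-[3-(benzyloxy)-4,5-dimethoxyphenyl]-7,8-dimethoxychroman-4-one | COc1cc([C@@H]2CC(=O)c3ccc(OC)c(OC)c3O2)cc(OCc2ccccc2)c1OC | intermediate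
15 | (2S)-2-(3-hydroxy-4,5-dimethoxyphenyl)-7,8-dimethoxychroman-4-one | COc1cc([C@@H]2CC(=O)c3ccc(OC)c(OC)c3O2)cc(O)c1OC | target

**Step count**
Total step count: 11.
Longest linear sequence: 10 steps (steps 2 to 11, from 3).

**Steps most likely to fail**

Step 9.
- What may go wrong: oxidative addition may be slow at the electron-rich, doubly ortho-substituted bromide. The palladium alkoxide may undergo β-hydride loss or retro-allylative C2–C3 cleavage, leading to hydrodebromination. The exocyclic double bond may also migrate into ring C through palladium hydride species.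
- Fallback: it sets out from 11 and inverts the polarity at C8a. Double lithiation (n-BuLi, 2.2 equiv, THF, −78 °C; O–H first, then Br–Li exchange), trapping with B(OiPr)3 and mild aqueous work-up should give the arylboronic acid F1. An intramolecular Chan–Lam coupling (Cu(OAc)2, pyridine, 4 Å molecular sieves, air, CH2Cl2, rt) should then form the same C8a–O1 bond on divalent copper. The C2–O bond is again untouched, so configuration is retained, and the route is rejoined at 12.

Step 5.
- What may go wrong: facial selectivity may be insufficient with the crowded ortho-bromo enol silane. An uncatalysed silyl-cation background reaction may compete. Dehydration or retro-aldol cleavage may occur during hydrolysis of the silyl ether. If 8 or 14 crystallises, recrystallisation could raise the enantiomeric purity.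
- Fallback: it sets out from 5 and 2 and moves the stereocontrol to an epoxidation. Claisen–Schmidt condensation (KOH, EtOH, rt) should give the (E)-chalcone F2. Juliá–Colonna epoxidation with poly-D-leucine (urea–H2O2, DBU, THF) should give the (2S,3R)-epoxy ketone F3. Reductive opening of its Cα–O bond with the selenide reagent from (PhSe)2 and NaBH4 (EtOH, AcOH, 0 °C) leaves the benzylic C–O bond in place and rejoins the route at 8.

Step 7.
- What may go wrong: methylenation may be sluggish at the ketone twisted by the ortho bromine. Prolonged heating could cause loss of the β-silyloxy group or drift of the new alkene into conjugation.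
- Fallback: it sets out from 9 and replaces the titanium carbene by a polar addition–elimination (Peterson olefination). Me3SiCH2MgCl with CeCl3 (THF, −78 to 0 °C) should add to the ketone without enolising it to give the β-hydroxysilane F4. KH (THF, 0 °C) should then induce syn-elimination to the terminal alkene only, rejoining the route at 10.

**Further compounds**
F1 | step 9 | {2-[(4S)-4-[3-(benzyloxy)-4,5-dimethoxyphenyl]-4-hydroxybut-1-en-2-yl]-5,6-dimethoxyphenyl}boronic acid | COc1cc([C@@H](O)CC(=C)c2ccc(OC)c(OC)c2B(O)O)cc(OCc2ccccc2)c1OC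
F2 | step 5 | (E)-3-[3-(benzyloxy)-4,5-dimethoxyphenyl]-1-(2-bromo-3,4-dimethoxyphenyl)prop-2-en-1-one | COc1cc(/C=C/C(=O)c2ccc(OC)c(OC)c2Br)cc(OCc2ccccc2)c1OC
F3 | step 5 | [(2S,3R)-3-[3-(benzyloxy)-4,5-dimethoxyphenyl]oxiran-2-yl](2-bromo-3,4-dimethoxyphenyl)methanone | COc1cc([C@H]2O[C@@H]2C(=O)c3ccc(OC)c(OC)c3Br)cc(OCc3ccccc3)c1OC
F4 | step 7 | (4S)-4-[3-(benzyloxy)-4,5-dimethoxyphenyl]-2-(2-bromo-3,4-dimethoxyphenyl)-4-[(tert-butyldimethylsilyl)oxy]-1-(trimethylsilyl)butan-2-ol (C2 epimers) | COc1cc([C@@H](O[Si](C)(C)C(C)(C)C)CC(O)(C[Si](C)(C)C)c2ccc(OC)c(OC)c2Br)cc(OCc2ccccc2)c1OC
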